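**Plan**
Numbering: ring A has C1 (CO2H), C2 (ether O), C4 (OMe) and C6 (pentanoyl). Ring B has C1' (ether O), C2' (pentyl), and C4' and C6' (OH).
Cuts: the C6' hydroxyl goes back to a C6' formyl group and the acid to its methyl ester. Ring B is then cut at C4'-C5' and C6'-C1' into a 2-aryloxy-3-pentylfuran and propynal. The furan is cut at C2-OAr, C3-pentyl and C5-CHO, and ring A at its C6-acyl bond.
Enabling feature: in ring B the ether carbon C1' and the hydroxyl carbon C4' are 1,4 to each other, with C2' (pentyl) and C3' (H) between them. This is the C2-C3-C4-C5 array of a furan, whose ring oxygen spans these two carbons and ends as the C4' hydroxyl.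
Forward: ring A is bought and substituted (steps 1-5), then joined through oxygen to a bromofurfural while both partners are still uncrowded (step 6). The furan is pentylated and loses its formyl group (steps 7-8). Ring B, the only ring built, closes in step 10, and two steps then adjust C6' and the ester.
Stereochemistry: the target has no stereocentre. The racemic centres formed on the way (carbinol/phthalide carbon, cycloadduct bridgeheads) are removed by oxidation or aromatisation.

Key step: step 10

Assumption: the target is drawn as the open keto acid. Like other 2-acylbenzoic acids it can equilibrate with its 3-butyl-3-hydroxyphthalide ring tautomer, and both forms are treated as one compound. The same applies to the keto acid of step 3.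

**Step 1**
Reactants: 1 2,4-dimethoxybenzoic acid
Product: 3 N,N-diethyl-2,4-dimethoxybenzamide, via 2,4-dimethoxybenzoyl chloride 2 (not isolated)
Conditions: SOCl2, DMF (cat.), toluene, 70 °C; concentrate; Et2NH (3 equiv), CH2Cl2, 0 °C → rt
Reagents that add atoms: diethylamine, CCNCC
Why: Acid chloride formation followed by Schotten-Baumann-type aminolysis is the standard route to the tertiary benzamide, which serves as a strong directing group for the next step.

**Step 2**
Reactants: 3 N,N-diethyl-2,4-dimethoxybenzamide; 4 pentanal
Product: 7 (±)-3-butyl-5,7-dimethoxyphthalide, via ortho-lithiated amide 5 (not isolated), via hydroxy amide 6 (not isolated)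
Conditions: s-BuLi, TMEDA, THF, −78 °C; 4, −78 °C → rt; aq. HCl quench; crude 6, TsOH·H2O (1.2 equiv), toluene, reflux
Reagents that add atoms: none
Why: In this directed ortho-metalation the amide binds s-BuLi/TMEDA and delivers it kinetically to C6 rather than to the position between the two methoxy groups, the aryllithium adds 1,2 to the aldehyde, and acid-catalysed lactonisation of the racemic carbinol onto the neighbouring amide expels diethylamine and so removes a group that is otherwise hard to hydrolyse.

**Step 3**
Reactants: 7 (±)-3-butyl-5,7-dimethoxyphthalide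
Product: 9 2,4-dimethoxy-6-pentanoylbenzoic acid, via sodium hydroxy carboxylate 8 (not isolated)
Conditions: NaOH, H2O/t-BuOH, 80 °C; KMnO4, 0 °C → rt; filter; HCl to pH 2
Reagents that add atoms: sodium hydroxide, [Na+].[OH-]
Why: Saponification holds the lactone open as its carboxylate, so alkaline KMnO4 oxidation of the secondary benzylic alcohol gives the aryl ketone and removes the stereocentre, while the phenol oxygens are still capped as methyl ethers.

**Step 4**
Reactants: 9 2,4-dimethoxy-6-pentanoylbenzoic acid
Product: 10 methyl 2,4-dimethoxy-6-pentanoylbenzoate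
Conditions: MeI, K2CO3, DMF, rt
Reagents that add atoms: iodomethane, CI
Why: SN2 O-alkylation of the carboxylate traps the open keto-acid form and gives the normal methyl ester rather than the 3-methoxyphthalide pseudo-ester that acid-catalysed esterification tends to produce.

**Step 5**
Reactants: 10 methyl 2,4-dimethoxy-6-pentanoylbenzoate
Product: 12 methyl 2-hydroxy-4-methoxy-6-pentanoylbenzoate, via aryloxydichloroborane 11 (not isolated)
Conditions: BCl3 (2.2 equiv), CH2Cl2, −78 → 0 °C; H2O
Reagents that add atoms: none
Why: In this chelation-controlled Lewis-acid ether cleavage, BCl3 bridges the ester carbonyl and the ortho methoxy oxygen in a six-membered chelate, so chloride removes only that methyl group and the 4-methoxy group, which has no carbonyl neighbour, is kept.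

**Step 6**
Reactants: 12 methyl 2-hydroxy-4-methoxy-6-pentanoylbenzoate; 13 4,5-dibromofurfural
Product: 14 methyl 2-[(3-bromo-5-formylfuran-2-yl)oxy]-4-methoxy-6-pentanoylbenzoate
Conditions: K2CO3, DMF, 70 °C
Reagents that add atoms: none
Why: In this nucleophilic aromatic substitution by addition-elimination only the C5 bromide is conjugated with the formyl group (a vinylogous acyl bromide), so the phenoxide displaces it and spares the C4 bromide, and each partner has just one flanking substituent at this stage, so the ether that is di-ortho-substituted in the target forms without crowding.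

**Step 7**
Reactants: 14 methyl 2-[(3-bromo-5-formylfuran-2-yl)oxy]-4-methoxy-6-pentanoylbenzoate; 15 pentylboronic acid
Product: 16 methyl 2-[(5-formyl-3-pentylfuran-2-yl)oxy]-4-methoxy-6-pentanoylbenzoate
Conditions: Pd(OAc)2 (5 mol %), SPhos (10 mol %), K3PO4, toluene/H2O, 90 °C
Reagents that add atoms: none
Why: This is a Suzuki-Miyaura sp2-sp3 coupling of a primary alkylboronic acid with a heteroaryl bromide, in which the bulky electron-rich biarylphosphine speeds reductive elimination enough to outrun beta-hydride elimination, and the ester, ketone and aldehyde tolerate the phosphate base.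

**Step 8**
Reactants: 16 methyl 2-[(5-formyl-3-pentylfuran-2-yl)oxy]-4-methoxy-6-pentanoylbenzoate
Product: 17 methyl 4-methoxy-6-pentanoyl-2-[(3-pentylfuran-2-yl)oxy]benzoate
Conditions: RhCl3·3H2O (5 mol %), dppp (10 mol %), diglyme, 160 °C, N2 sweep; filtration through Et3N-deactivated silica, used at once
Reagents that add atoms: none
Why: In this catalytic Tsuji-Wilkinson-type decarbonylation rhodium inserts into the formyl C-H bond, CO is extruded and reductive elimination leaves H at furan C5, the chelating bisphosphine allows CO to leave the metal so that the cycle turns over, and simple 2-aryloxyfurans are known to survive comparable heat.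

**Step 9**
Reactants: 18 propargyl alcohol
Product: 19 propynal
Conditions: CrO3, H2SO4, H2O, 2-10 °C, 40-60 mmHg, product trapped at −78 °C; dried, redistilled, kept cold as a toluene solution (no base)
Reagents that add atoms: none
Why: CrO3/H2SO4 (Jones-type) oxidation of the primary propargylic alcohol stops at the aldehyde because the volatile product is swept out of the aqueous oxidant under reduced pressure as it forms.

**Step 10**
Reactants: 17 methyl 4-methoxy-6-pentanoyl-2-[(3-pentylfuran-2-yl)oxy]benzoate; 19 propynal
Product: 21 methyl 2-(2-formyl-4-hydroxy-6-pentylphenoxy)-4-methoxy-6-pentanoylbenzoate, via oxanorbornadiene adduct 20 (not isolated)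
Conditions: 19 (3 equiv), BHT (1 mol %), toluene (1 M), 0 → 50 °C, dark, dry; then PPTS (10 mol %), rt
Reagents that add atoms: none
Why: The aryloxy oxygen polarises the furan so that C5 is its most nucleophilic terminus, and this carbon bonds first to the terminal (beta) carbon of the ynal while the carbon alpha to the formyl group closes slightly later onto C2, in a concerted but strongly asynchronous normal-electron-demand Diels-Alder reaction. Ring B is thus closed by an intermolecular (4+2) cycloaddition that forms C4'-C5' and C6'-C1' and gives the 7-oxanorbornadiene 20. In 20 the bridge oxygen and the aryloxy oxygen make C1' a ketal carbon, so trace acid ionises the C1'-O(bridge) bond to an aryloxy-stabilised cyclohexadienyl cation, and loss of the C4' proton aromatises the ring and leaves the former furan oxygen as the C4' hydroxyl. The closest known reaction type is the cycloaddition of 2-alkoxy- and 2-silyloxyfurans with propiolates, ynones and acetylenedicarboxylates, which gives hydroquinone monoethers by the same opening. No stereocentre has to be controlled, since both bridgeheads of racemic 20 become sp2 carbons. Two regioselectivities are needed: the orientation of addition (formyl on C6', next to the ether carbon) is secured by the matched donor-acceptor polarisation, with the C3 pentyl group far from the first-formed bond, and the direction of opening is secured because only C1' carries a second oxygen, whereas heterolysis at C4' would need an unstabilised secondary cation and would end in loss of the ring A phenol.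

**Step 11**
Reactants: 21 methyl 2-(2-formyl-4-hydroxy-6-pentylphenoxy)-4-methoxy-6-pentanoylbenzoate
Product: 22 methyl 2-[2-(formyloxy)-4-hydroxy-6-pentylphenoxy]-4-methoxy-6-pentanoylbenzoate
Conditions: mCPBA (1.3 equiv), CH2Cl2, 0 °C → rt
Reagents that add atoms: 3-chloroperoxybenzoic acid, O=C(OO)c1cccc(Cl)c1
Why: In this Baeyer-Villiger oxidation the peracid adds much faster to the aldehyde than to the ester-flanked ring A ketone, and in the Criegee adduct the ring B carbon, supported by the ortho aryloxy oxygen, migrates to give the aryl formate, as in the established conversion of 2-aryloxybenzaldehydes into 2-aryloxyphenols.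

**Step 12**
Reactants: 22 methyl 2-[2-(formyloxy)-4-hydroxy-6-pentylphenoxy]-4-methoxy-6-pentanoylbenzoate
Product: 24 2-(2,4-dihydroxy-6-pentylphenoxy)-4-methoxy-6-pentanoylbenzoic acid (target), via diphenol methyl ester 23 (not isolated)
Conditions: LiOH (6 equiv), degassed THF/H2O, argon, 0 °C → rt; 1 M HCl to pH 3, 0 °C
Reagents that add atoms: lithium hydroxide, [Li+].[OH-]
Why: In this saponification the formate is cleaved first and the crowded methyl ester follows through the known neighbouring-group acceleration in 2-acylbenzoates (hydroxide adds to the ketone and the alkoxide attacks the ester), while low temperature, aqueous medium and exclusion of air hold back Smiles migration of ring A to the new C6' phenoxide and autoxidation of ring B.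

**Compound list**
1 | 2,4-dimethoxybenzoic acid | COc1ccc(C(=O)O)c(OC)c1 | starting material
2 | 2,4-dimethoxybenzoyl chloride (not isolated) | COc1ccc(C(=O)Cl)c(OC)c1 | intermediate
3 | N,N-diethyl-2,4-dimethoxybenzamide | CCN(CC)C(=O)c1ccc(OC)cc1OC | intermediate
4 | pentanal | CCCCC=O | starting material
5 | N,N-diethyl-2-lithio-4,6-dimethoxybenzamide (not isolated) | [Li]c1cc(OC)cc(OC)c1C(=O)N(CC)CC | intermediate
6 | (±)-N,N-diethyl-2-(1-hydroxypentyl)-4,6-dimethoxybenzamide (crude, not isolated) | CCCCC(O)c1cc(OC)cc(OC)c1C(=O)N(CC)CC | intermediate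
7 | (±)-3-butyl-5,7-dimethoxyphthalide (3-butyl-5,7-dimethoxy-2-benzofuran-1(3H)-one) | CCCCC1OC(=O)c2c(OC)cc(OC)cc21 | intermediate
8 | (±)-sodium 2-(1-hydroxypentyl)-4,6-dimethoxybenzoate (not isolated) | CCCCC(O)c1cc(OC)cc(OC)c1C(=O)[O-].[Na+] | intermediate
9 | 2,4-dimethoxy-6-pentanoylbenzoic acid | CCCCC(=O)c1cc(OC)cc(OC)c1C(=O)O | intermediate
10 | methyl 2,4-dimethoxy-6-pentanoylbenzoate | CCCCC(=O)c1cc(OC)cc(OC)c1C(=O)OC | intermediate
11 | methyl 2-[(dichloroboranyl)oxy]-4-methoxy-6-pentanoylbenzoate (not isolated) | CCCCC(=O)c1cc(OC)cc(OB(Cl)Cl)c1C(=O)OC | intermediate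
12 | methyl 2-hydroxy-4-methoxy-6-pentanoylbenzoate | CCCCC(=O)c1cc(OC)cc(O)c1C(=O)OC | intermediate
13 | 4,5-dibromofurfural | O=Cc1cc(Br)c(Br)o1 | starting material
14 | methyl 2-[(3-bromo-5-formylfuran-2-yl)oxy]-4-methoxy-6-pentanoylbenzoate | CCCCC(=O)c1cc(OC)cc(Oc2oc(C=O)cc2Br)c1C(=O)OC | intermediate
15 | pentylboronic acid | CCCCCB(O)O | starting material
16 | methyl 2-[(5-formyl-3-pentylfuran-2-yl)oxy]-4-methoxy-6-pentanoylbenzoate | CCCCCc1cc(C=O)oc1Oc1cc(OC)cc(C(=O)CCCC)c1C(=O)OC | intermediate
17 | methyl 4-methoxy-6-pentanoyl-2-[(3-pentylfuran-2-yl)oxy]benzoate | CCCCCc1ccoc1Oc1cc(OC)cc(C(=O)CCCC)c1C(=O)OC | intermediate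
18 | propargyl alcohol | C#CCO | starting material
19 | propynal | C#CC=O | intermediate
20 | methyl 2-[(2-formyl-6-pentyl-7-oxabicyclo[2.2.1]hepta-2,5-dien-1-yl)oxy]-4-methoxy-6-pentanoylbenzoate (racemic, bridgeheads tied by the oxygen bridge, not isolated) | CCCCCC1=CC2OC1(Oc3cc(OC)cc(C(=O)CCCC)c3C(=O)OC)C(C=O)=C2 | intermediate
21 | methyl 2-(2-formyl-4-hydroxy-6-pentylphenoxy)-4-methoxy-6-pentanoylbenzoate | CCCCCc1cc(O)cc(C=O)c1Oc1cc(OC)cc(C(=O)CCCC)c1C(=O)OC | intermediate
22 | methyl 2-[2-(formyloxy)-4-hydroxy-6-pentylphenoxy]-4-methoxy-6-pentanoylbenzoate | CCCCCc1cc(O)cc(OC=O)c1Oc1cc(OC)cc(C(=O)CCCC)c1C(=O)OC | intermediate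
23 | methyl 2-(2,4-dihydroxy-6-pentylphenoxy)-4-methoxy-6-pentanoylbenzoate (not isolated) | CCCCCc1cc(O)cc(O)c1Oc1cc(OC)cc(C(=O)CCCC)c1C(=O)OC | intermediate
24 | 2-(2,4-dihydroxy-6-pentylphenoxy)-4-methoxy-6-pentanoylbenzoic acid | CCCCCc1cc(O)cc(O)c1Oc1cc(OC)cc(C(=O)CCCC)c1C(=O)O | target

**Total step count:** 12
**Longest linear sequence:** 11 (steps 1-8 and 10-12; step 9 is a one-step side branch)

**Steps most likely to fail**

1. Step 10. The second bond has to form at the furan terminus crowded by the pentyl and aryloxy groups. The cycloaddition may therefore be slower than polymerisation of the ynal or hydrolysis of the ketene-acetal-like furan. An open dipolar species may also lose its C5 proton and end in simple conjugate substitution. The fallback sets out from 17 and replaces the fragile ynal by commercial but-3-yn-2-one, which tolerates prolonged heating (toluene, 90-110 °C, sealed tube). The same addition and opening should lead through the bridged adduct methyl 2-[(2-acetyl-6-pentyl-7-oxabicyclo[2.2.1]hepta-2,5-dien-1-yl)oxy]-4-methoxy-6-pentanoylbenzoate F1 to the acetylphenol methyl 2-(2-acetyl-4-hydroxy-6-pentylphenoxy)-4-methoxy-6-pentanoylbenzoate F2. Baeyer-Villiger oxidation (mCPBA, CF3CO2H, CH2Cl2) should then give the aryl acetate methyl 2-(2-acetoxy-4-hydroxy-6-pentylphenoxy)-4-methoxy-6-pentanoylbenzoate F3. Only aryl or methyl can migrate in this ketone. The ring A ketone should react more slowly, because its migrating carbon has an ortho ester and no ortho or para donor, and its other group is a primary alkyl. LiOH as in step 12 cleaves the acetate, and the route is rejoined at 23 and hence 24.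

2. Step 8. CO extrusion from the electron-rich, push-pull aldehyde may stall, the catalyst may be blocked by retained CO, and the acid-sensitive product may decompose during long heating at 160 °C. The fallback sets out from 16 and changes the oxidation level. Pinnick oxidation (NaClO2, NaH2PO4, 2-methyl-2-butene, t-BuOH/H2O) should give 5-[5-methoxy-2-(methoxycarbonyl)-3-pentanoylphenoxy]-4-pentylfuran-2-carboxylic acid F4. Catalytic protodecarboxylation (Ag2CO3 10 mol %, AcOH 5 mol %, DMSO, 120 °C) follows, which is the classical way to simple 2-aryloxyfurans. The route is rejoined at 17.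

3. Step 11. Hydride migration in the Criegee adduct may compete with aryl migration, because the twisted aryloxy group donates only weakly into ring B. The free para-aryloxyphenol may also be over-oxidised by the peracid. The fallback sets out from 21 and masks the phenol first. Ac2O/pyridine should give methyl 2-(4-acetoxy-2-formyl-6-pentylphenoxy)-4-methoxy-6-pentanoylbenzoate F5. This is oxidised with 30 % H2O2 and catalytic bis(2-nitrophenyl) diselenide in CH2Cl2, a perseleninic acid oxidation known to favour aryl formates, to give methyl 2-[4-acetoxy-2-(formyloxy)-6-pentylphenoxy]-4-methoxy-6-pentanoylbenzoate F6. The LiOH treatment of step 12 removes both acyl groups, so the route is rejoined at 23 and hence 24 without an extra deprotection.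

**Further compounds**
F1 | step 10 | methyl 2-[(2-acetyl-6-pentyl-7-oxabicyclo[2.2.1]hepta-2,5-dien-1-yl)oxy]-4-methoxy-6-pentanoylbenzoate (racemic) | CCCCCC1=CC2OC1(Oc3cc(OC)cc(C(=O)CCCC)c3C(=O)OC)C(C(C)=O)=C2
F2 | step 10 | methyl 2-(2-acetyl-4-hydroxy-6-pentylphenoxy)-4-methoxy-6-pentanoylbenzoate | CCCCCc1cc(O)cc(C(C)=O)c1Oc1cc(OC)cc(C(=O)CCCC)c1C(=O)OC
F3 | step 10 | methyl 2-(2-acetoxy-4-hydroxy-6-pentylphenoxy)-4-methoxy-6-pentanoylbenzoate | CCCCCc1cc(O)cc(OC(C)=O)c1Oc1cc(OC)cc(C(=O)CCCC)c1C(=O)OC
F4 | step 8 | 5-[5-methoxy-2-(methoxycarbonyl)-3-pentanoylphenoxy]-4-pentylfuran-2-carboxylic acid | CCCCCc1cc(C(=O)O)oc1Oc1cc(OC)cc(C(=O)CCCC)c1C(=O)OC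
F5 | step 11 | methyl 2-(4-acetoxy-2-formyl-6-pentylphenoxy)-4-methoxy-6-pentanoylbenzoate | CCCCCc1cc(OC(C)=O)cc(C=O)c1Oc1cc(OC)cc(C(=O)CCCC)c1C(=O)OC
F6 | step 11 | methyl 2-[4-acetoxy-2-(formyloxy)-6-pentylphenoxy]-4-methoxy-6-pentanoylbenzoate | CCCCCc1cc(OC(C)=O)cc(OC=O)c1Oc1cc(OC)cc(C(=O)CCCC)c1C(=O)OC
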